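## Retrosynthetic overview

1. Target 44 ⇐ acylal-protected bromotetrahydrofuran macrolide 43 ⇐ macrolide diol 42. The last ring is closed by bromonium-induced 5-endo attack of the free C16-OH on the C18=C19 alkene of the intact macrolide.
2. 42 ⇐ seco acid 40 by macrolactonisation of the C1 acid onto the C17-OH (second ring). 40 ⇐ Nozaki–Hiyama–Kishi union of the C17 aldehyde 37 with the C18–C25 vinyl iodide 12.
3. 37 ⇐ acetyloxazole 29 by formyl-olefination, crotylboration and cross-metathesis. The oxazole (first ring) is built on the chain from the C10 acid 26 and the serine-derived aminoketone 15 by cyclodehydration, then dehydrogenation.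
4. 26 ⇐ (S)-citronellal 20 (C10–C15, C13 methyl) and a glycolate aldol (C15, C16). 12 ⇐ (R)-lactic acid 1 (C24), propargyl bromide 3 and propargyl alcohol 6.
5. Ring order: oxazole → macrolactone → bromotetrahydrofuran.

Assumption: the target is made exactly as drawn (4S,5R,13S,15S,16R,17R,18S,19R,24S; 2E,6E,21Z), with the chain numbered C1 (lactone carbonyl) to C25 (acid); compounds 1, 3, 6, 13, 16, 17, 20, 30, 33 and 36 are bought.

## Route

Step 1
Reactants: 1 (R)-lactic acid
Product: 2 (2R,5R)-2-tert-butyl-5-methyl-1,3-dioxolan-4-one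
Conditions: pivalaldehyde, p-TsOH (cat.), H2SO4 (cat.), pentane, reflux, Dean–Stark; recrystallise from pentane at −78 °C
Reagents that add atoms: pivalaldehyde, CC(C)(C)C=O
Why: Seebach acetalisation; the acetal carbon equilibrates to the cis isomer (tert-butyl cis to methyl), which stores the lactate chirality for the alkylation.

Step 2
Reactants: 2 (2R,5R)-2-tert-butyl-5-methyl-1,3-dioxolan-4-one; 3 propargyl bromide
Product: 5 (2R,5S)-2-tert-butyl-5-methyl-5-(prop-2-yn-1-yl)-1,3-dioxolan-4-one, via lithium enolate 4 (not isolated)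
Conditions: lithium diisopropylamide, THF, −78 °C; then 3, −78 → −30 °C
Reagents that add atoms: none
Why: Seebach self-regeneration of stereocentres; the planar enolate is alkylated anti to the tert-butyl group, so propargyl replaces H with retention and sets the quaternary C24 (S in the target).

Step 3
Reactants: 6 propargyl alcohol
Product: 8 (E)-3-iodo-2-methylprop-2-en-1-ol, via alkenylalane 7 (not isolated)
Conditions: Me3Al, Cp2ZrCl2 (25 mol%), CH2Cl2, 0 °C → rt; then I2, THF, −30 → 0 °C; aq. KNaC4H4O6 (potassium sodium tartrate)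
Reagents that add atoms: trimethylaluminium, C[Al](C)C; iodine, II
Why: Negishi zirconium-catalysed syn-carboalumination places Me on the internal and Al on the terminal carbon, and iodinolysis with retention gives the E vinyl iodide (future C18=C19 geometry and C19 methyl).

Step 4
Reactants: 8 (E)-3-iodo-2-methylprop-2-en-1-ol
Product: 9 (E)-3-bromo-1-iodo-2-methylprop-1-ene
Conditions: CBr4, PPh3, CH2Cl2, 0 °C
Reagents that add atoms: carbon tetrabromide, BrC(Br)(Br)Br
Why: Appel bromination of a primary allylic alcohol; the alkene geometry is untouched.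

Step 5
Reactants: 5 (2R,5S)-2-tert-butyl-5-methyl-5-(prop-2-yn-1-yl)-1,3-dioxolan-4-one; 9 (E)-3-bromo-1-iodo-2-methylprop-1-ene
Product: 10 (2R,5S)-2-tert-butyl-5-[(5E)-6-iodo-5-methylhex-5-en-2-yn-1-yl]-5-methyl-1,3-dioxolan-4-one
Conditions: CuI (copper monoiodide), NaI, Cs2CO3, DMF, rt
Reagents that add atoms: none
Why: Copper-mediated coupling of a terminal alkyne with a primary allylic bromide (Jeffery type, attack at the unhindered CH2) gives the skipped enyne and leaves the vinyl iodide intact.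

Step 6
Reactants: 10 (2R,5S)-2-tert-butyl-5-[(5E)-6-iodo-5-methylhex-5-en-2-yn-1-yl]-5-methyl-1,3-dioxolan-4-one
Product: 12 (2R,5S)-2-tert-butyl-5-[(2Z,5E)-6-iodo-5-methylhexa-2,5-dien-1-yl]-5-methyl-1,3-dioxolan-4-one, via alkenylborane 11 (not isolated)
Conditions: Cy2BH (commercial), THF, 0 °C → rt; then AcOH, rt
Reagents that add atoms: none
Why: Syn hydroboration of the internal alkyne by the hindered dialkylborane, then protodeboronation with retention (Brown–Zweifel cis-alkene synthesis), sets the 21Z alkene; the trisubstituted iodoalkene and the acylal are inert.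

Step 7
Reactants: 13 N-Boc-L-serine N-methoxy-N-methylamide
Product: 14 tert-butyl [(2S)-1-hydroxy-3-oxobutan-2-yl]carbamate
Conditions: MeMgBr (3.5 equiv), THF, −15 → 0 °C; 1 M HCl quench
Reagents that add atoms: methylmagnesium bromide, C[Mg]Br
Why: Weinreb ketone synthesis; the chelated tetrahedral intermediate stops at the methyl ketone, with excess Grignard covering OH and NH.

Step 8
Reactants: 14 tert-butyl [(2S)-1-hydroxy-3-oxobutan-2-yl]carbamate
Product: 15 (3S)-3-amino-4-hydroxybutan-2-one hydrochloride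
Conditions: HCl (4 M in dioxane), 0 °C → rt
Reagents that add atoms: hydrogen chloride, Cl
Why: Acidolysis of the Boc carbamate; the α-aminoketone is kept as its salt to prevent self-condensation, and its stereocentre is later lost in the oxazole.

Step 9
Reactants: 16 (tert-butyldimethylsilyloxy)acetic acid; 17 (R)-4-benzyl-2-oxazolidinone
Product: 19 (R)-4-benzyl-3-[(tert-butyldimethylsilyloxy)acetyl]oxazolidin-2-one, via mixed pivalic anhydride 18 (not isolated)
Conditions: PivCl, Et3N, THF, −20 °C; then 17, LiCl, rt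
Reagents that add atoms: none
Why: N-acylation of the oxazolidinone through the mixed anhydride (LiCl/Et3N activation); attack occurs at the less hindered glycolyl carbonyl.

Step 10
Reactants: 19 (R)-4-benzyl-3-[(tert-butyldimethylsilyloxy)acetyl]oxazolidin-2-one; 20 (S)-citronellal
Product: 22 (4R)-4-benzyl-3-[(2R,3S,5S)-2-(tert-butyldimethylsilyloxy)-3-hydroxy-5,9-dimethyldec-8-enoyl]oxazolidin-2-one, via boron enolate 21 (not isolated)
Conditions: Bu2BOTf, Et3N, CH2Cl2, −78 → 0 °C; then 20, −78 → 0 °C; pH 7 buffer, MeOH, H2O2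
Reagents that add atoms: none
Why: Evans syn glycolate aldol through the Zimmerman–Traxler chair of the Z boron enolate; the (R)-auxiliary sets C15 (S) and C16 (R) in a 15,16-syn relationship, with the remote C13 methyl a spectator.

Step 11
Reactants: 22 (4R)-4-benzyl-3-[(2R,3S,5S)-2-(tert-butyldimethylsilyloxy)-3-hydroxy-5,9-dimethyldec-8-enoyl]oxazolidin-2-one
Product: 23 (2R,3S,5S)-2-(tert-butyldimethylsilyloxy)-3-hydroxy-N-methoxy-N,5,9-trimethyldec-8-enamide
Conditions: MeONHMe·HCl, Me3Al, CH2Cl2, −20 → 0 °C; aq. KNaC4H4O6 (potassium sodium tartrate)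
Reagents that add atoms: N,O-dimethylhydroxylamine hydrochloride, CNOC.Cl
Why: Weinreb transamination by the aluminium amide, assisted by the free β-hydroxyl, releases the auxiliary and leaves a C17 acyl group that tolerates the later basic and organometallic steps.

Step 12
Reactants: 23 (2R,3S,5S)-2-(tert-butyldimethylsilyloxy)-3-hydroxy-N-methoxy-N,5,9-trimethyldec-8-enamide
Product: 24 (2R,3S,5S)-2-(tert-butyldimethylsilyloxy)-N,3-dimethoxy-N,5,9-trimethyldec-8-enamide
Conditions: Me3OBF4, 1,8-bis(dimethylamino)naphthalene, 4 Å MS, CH2Cl2, rt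
Reagents that add atoms: trimethyloxonium tetrafluoroborate, C[O+](C)C.F[B-](F)(F)F
Why: Non-basic O-methylation with Meerwein salt avoids retro-aldol and silyl migration and installs the C15 methyl ether before a nucleophilic oxazole nitrogen is present.

Step 13
Reactants: 24 (2R,3S,5S)-2-(tert-butyldimethylsilyloxy)-N,3-dimethoxy-N,5,9-trimethyldec-8-enamide
Product: 26 (4S,6S,7R)-7-(tert-butyldimethylsilyloxy)-6-methoxy-8-[methoxy(methyl)amino]-4-methyl-8-oxooctanoic acid, via aldehyde 25 (not isolated)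
Conditions: O3, CH2Cl2/MeOH, −78 °C; Me2S; then NaClO2, NaH2PO4, 2-methyl-2-butene, t-BuOH/H2O, rt
Reagents that add atoms: ozone, [O-][O+]=O; sodium chlorite, [Na+].[O-]Cl=O
Why: Ozonolysis of the only alkene followed by Pinnick oxidation turns the isopropylidene end into the C10 acid without touching a stereocentre.

Step 14
Reactants: 26 (4S,6S,7R)-7-(tert-butyldimethylsilyloxy)-6-methoxy-8-[methoxy(methyl)amino]-4-methyl-8-oxooctanoic acid; 15 (3S)-3-amino-4-hydroxybutan-2-one hydrochloride
Product: 27 N-[(2S)-1-hydroxy-3-oxobutan-2-yl] amide of acid 26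
Conditions: EDC·HCl, HOBt, N-methylmorpholine, CH2Cl2, 0 °C → rt
Reagents that add atoms: none
Why: Carbodiimide amide coupling gives the acyl-serine-type amide that corresponds to the acyl-seryl intermediate of the biosynthesis.

Step 15
Reactants: 27 N-[(2S)-1-hydroxy-3-oxobutan-2-yl] amide of acid 26
Product: 29 (2R,3S,5S)-7-(4-acetyl-1,3-oxazol-2-yl)-2-(tert-butyldimethylsilyloxy)-N,3-dimethoxy-N,5-dimethylheptanamide, via oxazoline 28 (not isolated)
Conditions: Deoxo-Fluor, CH2Cl2, −20 °C; then BrCCl3, DBU, 0 °C → rt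
Reagents that add atoms: none
Why: Wipf–Williams one-pot oxazole synthesis; cyclodehydration of the β-hydroxy amide gives the oxazoline, and bromination–dehydrobromination at its acidic C4–H aromatises it, in the same heterocyclisation-then-dehydrogenation order as the biosynthesis.

Step 16
Reactants: 29 (2R,3S,5S)-7-(4-acetyl-1,3-oxazol-2-yl)-2-(tert-butyldimethylsilyloxy)-N,3-dimethoxy-N,5-dimethylheptanamide; 30 diethyl [(E)-2-(cyclohexylamino)ethenyl]phosphonate
Product: 32 (2R,3S,5S)-2-(tert-butyldimethylsilyloxy)-N,3-dimethoxy-N,5-dimethyl-7-{4-[(2E)-4-oxobut-2-en-2-yl]-1,3-oxazol-2-yl}heptanamide, via N-cyclohexyl azadiene 31 (not isolated)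
Conditions: 30, NaH, THF, 0 °C; then 29, rt; then aq. oxalic acid, THF, rt
Reagents that add atoms: water, O
Why: Nagata formyl-olefination (Horner–Wadsworth–Emmons of the metallated enamine phosphonate, then imine hydrolysis) converts the methyl ketone into the β-methyl enal; acid hydrolysis equilibrates to the E isomer (oxazole trans to CHO), and the stabilised anion leaves the Weinreb amide alone.

Step 17
Reactants: 32 (2R,3S,5S)-2-(tert-butyldimethylsilyloxy)-N,3-dimethoxy-N,5-dimethyl-7-{4-[(2E)-4-oxobut-2-en-2-yl]-1,3-oxazol-2-yl}heptanamide; 33 (Z)-crotylboronic acid pinacol ester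
Product: 34 homoallylic alcohol: 32 with the CHO replaced by (4S,5R)-CH(OH)–CH(CH3)–CH=CH2 (C5 hydroxyl and C4 methyl syn; target numbering)
Conditions: (R)-TRIP phosphoric acid (5–10 mol%), 4 Å MS, toluene, −30 °C
Reagents that add atoms: none
Why: Chiral phosphoric acid-catalysed crotylboration (Antilla type); the closed chair transition state turns the Z-crotyl geometry into the 4,5-syn relationship, and the (R)-catalyst selects the aldehyde face that gives 5R,4S.

Step 18
Reactants: 34 homoallylic alcohol Weinreb amide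
Product: 35 C17 aldehyde: (2R,3S,5S)-2-(tert-butyldimethylsilyloxy)-3-methoxy-5-methylheptanal carrying at C7 the 2-oxazolyl group with the 4-[(2E,4R,5S)-4-hydroxy-5-methylhepta-2,6-dien-2-yl] substituent
Conditions: i-Bu2AlH (2.2 equiv), THF, −78 °C; aq. KNaC4H4O6 (potassium sodium tartrate)
Reagents that add atoms: none
Why: Weinreb amide reduction stops at the chelated hemiaminal and gives the aldehyde on work-up; the first equivalent deprotonates the C5 hydroxyl, and no ester is present yet.

Step 19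
Reactants: 35 C17 aldehyde with terminal alkene; 36 tert-butyl acrylate
Product: 37 C1–C17 aldehyde tert-butyl (2E)-enoate (C5-OH free, C16-OTBS, C15-OMe)
Conditions: RuCl2(H2IMes)(=CH-C6H4-2-OiPr) (second-generation Hoveyda–Grubbs catalyst, 5 mol%), CH2Cl2, 40 °C
Reagents that add atoms: none
Why: Olefin cross-metathesis of a terminal alkene with an acrylate is E-selective; the trisubstituted C6=C7 alkene and the aldehyde do not react.

Step 20
Reactants: 37 C1–C17 aldehyde tert-butyl enoate; 12 (2R,5S)-2-tert-butyl-5-[(2Z,5E)-6-iodo-5-methylhexa-2,5-dien-1-yl]-5-methyl-1,3-dioxolan-4-one (2 equiv)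
Product: 38 full-chain tert-butyl ester with free C17-OH (16,17-anti; C17 as in the target), C16-OTBS, C5-OH and the C24/C25 acylal
Conditions: CrCl2 (6 equiv), NiCl2 (1 mol%), DMSO, rt
Reagents that add atoms: none
Why: Nozaki–Hiyama–Kishi coupling; the alkenylchromium species (trivalent chromium) adds only to the aldehyde with retention of the E geometry, and polar Felkin–Anh control by the α-silyloxy group, reinforced by 1,3-anti induction from the β-methoxy group, gives the 16,17-anti alcohol.

Step 21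
Reactants: 38 full-chain tert-butyl ester
Product: 40 seco acid (C1 CO2H; C5-OH and C17-OH free; C16-OTBS), via tris-TMS derivative 39 (not isolated)
Conditions: TMSOTf, 2,6-lutidine, CH2Cl2, 0 °C; then aq. citric acid, THF
Reagents that add atoms: none
Why: Silyl triflate-mediated tert-butyl ester cleavage (loss of isobutene) needs neither protic acid nor hydroxide, so the acylal, the TBS ether and the allylic alcohols survive; the transient TMS ester and TMS ethers hydrolyse on work-up.

Step 22
Reactants: 40 seco acid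
Product: 41 macrolactone (C1–O17) with C16-OTBS, C5-OH and the acylal
Conditions: 2-methyl-6-nitrobenzoic anhydride (MNBA), DMAP, CH2Cl2, rt, slow addition, 1 mM
Reagents that add atoms: none
Why: Shiina macrolactonisation at high dilution, mirroring the thioesterase ring closure; only the C17 hydroxyl can reach C1, because the C5 hydroxyl would need a cis-enoate to lactonise and O16 is silylated.

Step 23
Reactants: 41 macrolactone silyl ether
Product: 42 macrolide diol (C16-OH and C5-OH free; acylal-protected terminus)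
Conditions: HF·pyridine, pyridine, THF, 0 °C → rt
Reagents that add atoms: none
Why: Buffered fluoride desilylation frees the C16 hydroxyl without acyl migration or acylal cleavage.

Step 24
Reactants: 42 macrolide diol
Product: 43 bromotetrahydrofuran macrolide (18S,19R) with the acylal-protected terminus
Conditions: 2,4,4,6-tetrabromocyclohexa-2,5-dienone (TBCO, 1.1 equiv), CH2Cl2, −20 → 0 °C, dark
Reagents that add atoms: TBCO, BrC1=CC(Br)(Br)C=C(Br)C1=O
Why: Biomimetic bromonium-induced 5-endo etherification; bromonium formation at the other alkenes is reversible and only C18=C19 has a hydroxyl placed to trap it at its tertiary carbon, and anti addition across the E alkene in the A(1,3)-minimised rotamer (C17–H eclipsing the alkene) puts Br cis to the C19 methyl and trans to the C17 acyloxy group.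

Step 25
Reactants: 43 bromotetrahydrofuran macrolide acylal
Product: 44 target CNP0163177.2
Conditions: LiOH (2 equiv), THF/H2O, 0 °C; then 1 M HCl to pH 3
Reagents that add atoms: lithium hydroxide, [Li+].[OH-]
Why: Mild saponification of the acylal (dioxolanone), which is far more electrophilic than the hindered enoate lactone, releases pivalaldehyde and the α-hydroxy acid without touching a stereocentre.

## Compound list

1 | (R)-lactic acid | C[C@@H](O)C(=O)O | starting material
2 | (2R,5R)-2-tert-butyl-5-methyl-1,3-dioxolan-4-one | C[C@H]1O[C@@H](C(C)(C)C)OC1=O | intermediate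
3 | propargyl bromide | BrCC#C | starting material
4 | lithium enolate of 2 | [Li+].[O-]C1=C(C)O[C@@H](C(C)(C)C)O1 | intermediate (not isolated)
5 | (2R,5S)-2-tert-butyl-5-methyl-5-(prop-2-yn-1-yl)-1,3-dioxolan-4-one | C#CC[C@]1(C)O[C@@H](C(C)(C)C)OC1=O | intermediate
6 | propargyl alcohol | OCC#C | starting material
7 | (E)-alkenylalane (O,C-bis(dimethylaluminium) species) | C[Al](C)OC/C(C)=C/[Al](C)C | intermediate (not isolated)
8 | (E)-3-iodo-2-methylprop-2-en-1-ol | OC/C(C)=C/I | intermediate
9 | (E)-3-bromo-1-iodo-2-methylprop-1-ene | BrC/C(C)=C/I | intermediate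
10 | (2R,5S)-2-tert-butyl-5-[(5E)-6-iodo-5-methylhex-5-en-2-yn-1-yl]-5-methyl-1,3-dioxolan-4-one | I/C=C(\C)CC#CC[C@]1(C)O[C@@H](C(C)(C)C)OC1=O | intermediate
11 | alkenyl(dicyclohexyl)borane (one regioisomer drawn; both give 12) | I/C=C(\C)C/C=C(\C[C@]1(C)O[C@@H](C(C)(C)C)OC1=O)B(C1CCCCC1)C1CCCCC1 | intermediate (not isolated)
12 | (2R,5S)-2-tert-butyl-5-[(2Z,5E)-6-iodo-5-methylhexa-2,5-dien-1-yl]-5-methyl-1,3-dioxolan-4-one (C18–C25) | I/C=C(\C)C/C=C\C[C@]1(C)O[C@@H](C(C)(C)C)OC1=O | intermediate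
13 | N-Boc-L-serine N-methoxy-N-methylamide | CON(C)C(=O)[C@@H](NC(=O)OC(C)(C)C)CO | starting material
14 | tert-butyl [(2S)-1-hydroxy-3-oxobutan-2-yl]carbamate | CC(=O)[C@@H](NC(=O)OC(C)(C)C)CO | intermediate
15 | (3S)-3-amino-4-hydroxybutan-2-one hydrochloride | CC(=O)[C@@H]([NH3+])CO.[Cl-] | intermediate
16 | (tert-butyldimethylsilyloxy)acetic acid | CC(C)(C)[Si](C)(C)OCC(=O)O | starting material
17 | (R)-4-benzyl-2-oxazolidinone | O=C1N[C@H](Cc2ccccc2)CO1 | starting material
18 | mixed pivalic anhydride of 16 | CC(C)(C)C(=O)OC(=O)CO[Si](C)(C)C(C)(C)C | intermediate (not isolated)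
19 | (R)-4-benzyl-3-[(tert-butyldimethylsilyloxy)acetyl]oxazolidin-2-one | CC(C)(C)[Si](C)(C)OCC(=O)N1[C@H](Cc2ccccc2)COC1=O | intermediate
20 | (S)-citronellal | CC(C)=CCC[C@H](C)CC=O | starting material
21 | (Z)-dibutylboron enolate of 19 | CCCCB(CCCC)O/C(=C\O[Si](C)(C)C(C)(C)C)N1[C@H](Cc2ccccc2)COC1=O | intermediate (not isolated)
22 | syn-aldol adduct, (2R,3S,5S)-acyl chain on the (4R)-auxiliary | O=C([C@H](O[Si](C)(C)C(C)(C)C)[C@@H](O)C[C@@H](C)CCC=C(C)C)N1[C@H](Cc2ccccc2)COC1=O | intermediate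
23 | (2R,3S,5S)-β-hydroxy Weinreb amide | CON(C)C(=O)[C@H](O[Si](C)(C)C(C)(C)C)[C@@H](O)C[C@@H](C)CCC=C(C)C | intermediate
24 | (2R,3S,5S)-β-methoxy Weinreb amide | CON(C)C(=O)[C@H](O[Si](C)(C)C(C)(C)C)[C@@H](OC)C[C@@H](C)CCC=C(C)C | intermediate
25 | C10 aldehyde | CON(C)C(=O)[C@H](O[Si](C)(C)C(C)(C)C)[C@@H](OC)C[C@@H](C)CCC=O | intermediate (not isolated)
26 | (4S,6S,7R) C10 acid | CON(C)C(=O)[C@H](O[Si](C)(C)C(C)(C)C)[C@@H](OC)C[C@@H](C)CCC(=O)O | intermediate
27 | N-(1-hydroxy-3-oxobutan-2-yl) amide of 26 | CON(C)C(=O)[C@H](O[Si](C)(C)C(C)(C)C)[C@@H](OC)C[C@@H](C)CCC(=O)N[C@@H](CO)C(C)=O | intermediate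
28 | 4-acetyl-4,5-dihydrooxazole (oxazoline) | CON(C)C(=O)[C@H](O[Si](C)(C)C(C)(C)C)[C@@H](OC)C[C@@H](C)CCC1=N[C@H](C(C)=O)CO1 | intermediate (not isolated)
29 | 4-acetyloxazole Weinreb amide | CON(C)C(=O)[C@H](O[Si](C)(C)C(C)(C)C)[C@@H](OC)C[C@@H](C)CCc1nc(co1)C(C)=O | intermediate
30 | diethyl [(E)-2-(cyclohexylamino)ethenyl]phosphonate | CCOP(=O)(OCC)/C=C/NC1CCCCC1 | starting material
31 | N-cyclohexyl imine of enal 32 | CON(C)C(=O)[C@H](O[Si](C)(C)C(C)(C)C)[C@@H](OC)C[C@@H](C)CCc1nc(co1)/C(C)=C/C=N/C1CCCCC1 | intermediate (not isolated)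
32 | (E)-β-methyl enal (C5 aldehyde) | CON(C)C(=O)[C@H](O[Si](C)(C)C(C)(C)C)[C@@H](OC)C[C@@H](C)CCc1nc(co1)/C(C)=C/C=O | intermediate
33 | (Z)-crotylboronic acid pinacol ester | C/C=C\CB1OC(C)(C)C(C)(C)O1 | starting material
34 | (4S,5R) homoallylic alcohol Weinreb amide | CON(C)C(=O)[C@H](O[Si](C)(C)C(C)(C)C)[C@@H](OC)C[C@@H](C)CCc1nc(co1)/C(C)=C/[C@H](O)[C@@H](C)C=C | intermediate
35 | C17 aldehyde with terminal alkene | O=C[C@H](O[Si](C)(C)C(C)(C)C)[C@@H](OC)C[C@@H](C)CCc1nc(co1)/C(C)=C/[C@H](O)[C@@H](C)C=C | intermediate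
36 | tert-butyl acrylate | C=CC(=O)OC(C)(C)C | starting material
37 | C1–C17 aldehyde tert-butyl (2E)-enoate | O=C[C@H](O[Si](C)(C)C(C)(C)C)[C@@H](OC)C[C@@H](C)CCc1nc(co1)/C(C)=C/[C@H](O)[C@@H](C)/C=C/C(=O)OC(C)(C)C | intermediate
38 | full-chain tert-butyl ester, C17-OH free | O[C@@H](/C=C(\C)C/C=C\C[C@]1(C)O[C@@H](C(C)(C)C)OC1=O)[C@H](O[Si](C)(C)C(C)(C)C)[C@@H](OC)C[C@@H](C)CCc1nc(co1)/C(C)=C/[C@H](O)[C@@H](C)/C=C/C(=O)OC(C)(C)C | intermediate
39 | tris-TMS derivative (TMS ester, 5-O-TMS, 17-O-TMS) | C[Si](C)(C)O[C@@H](/C=C(\C)C/C=C\C[C@]1(C)O[C@@H](C(C)(C)C)OC1=O)[C@H](O[Si](C)(C)C(C)(C)C)[C@@H](OC)C[C@@H](C)CCc1nc(co1)/C(C)=C/[C@H](O[Si](C)(C)C)[C@@H](C)/C=C/C(=O)O[Si](C)(C)C | intermediate (not isolated)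
40 | seco acid | O[C@@H](/C=C(\C)C/C=C\C[C@]1(C)O[C@@H](C(C)(C)C)OC1=O)[C@H](O[Si](C)(C)C(C)(C)C)[C@@H](OC)C[C@@H](C)CCc1nc(co1)/C(C)=C/[C@H](O)[C@@H](C)/C=C/C(=O)O | intermediate
41 | macrolactone, C16-OTBS | O1[C@@H](/C=C(\C)C/C=C\C[C@]2(C)O[C@@H](C(C)(C)C)OC2=O)[C@H](O[Si](C)(C)C(C)(C)C)[C@@H](OC)C[C@@H](C)CCc2nc(co2)/C(C)=C/[C@H](O)[C@@H](C)/C=C/C1=O | intermediate
42 | macrolide diol (C16-OH, C5-OH), acylal terminus | O1[C@@H](/C=C(\C)C/C=C\C[C@]2(C)O[C@@H](C(C)(C)C)OC2=O)[C@H](O)[C@@H](OC)C[C@@H](C)CCc2nc(co2)/C(C)=C/[C@H](O)[C@@H](C)/C=C/C1=O | intermediate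
43 | bromotetrahydrofuran macrolide, acylal terminus | CO[C@H]1C[C@@H](C)CCc2nc(co2)/C(C)=C/[C@H](O)[C@@H](C)/C=C/C(=O)O[C@@H]2[C@@H]1O[C@](C)(C/C=C\C[C@]3(C)O[C@@H](C(C)(C)C)OC3=O)[C@H]2Br | intermediate
44 | CNP0163177.2 | CO[C@H]1C[C@@H](C)CCc2nc(co2)/C(C)=C/[C@H](O)[C@@H](C)/C=C/C(=O)O[C@@H]2[C@@H]1O[C@](C)(C/C=C\C[C@](C)(O)C(=O)O)[C@H]2Br | target

## Step count and risks

Total steps: 25. Longest linear sequence: 17 steps (steps 9–25, from 16 and 17 to 44).

**Step 24 (late bromoetherification).** The macrolide carries four alkenes and an oxazole, and both chemoselectivity and the facial outcome rest on substrate control. The fallback sets out from 38 and comes back at 43 by closing the tetrahydrofuran before the macrocycle. HF·pyridine removes the TBS group of 38 to give the 16,17-diol tert-butyl ester F1. TBCO then cyclises it to the bromotetrahydrofuran hydroxy ester F2; only O16 can reach C19 in a 5-endo mode, and the same A(1,3) control operates on the open chain. TMSOTf/2,6-lutidine frees the bromotetrahydrofuran seco acid F3, and MNBA/DMAP lactonises it onto the C17 hydroxyl to give 43.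

**Step 16 (formyl-olefination of the methyl ketone).** Enolisation of the acetyl group and an E/Z mixture are the likely problems. The fallback sets out from 29 and comes back at 32. Ethynylmagnesium bromide at −78 °C adds to the ketone in preference to the Weinreb amide and gives the tertiary propargylic alcohol F4. A Meyer–Schuster rearrangement with Ph3PAuNTf2 and MoO2(acac)2 in toluene converts it into the thermodynamically favoured E enal 32.

**Step 22 (macrolactonisation of the free acid).** DMAP activation of a γ-branched enoic acid can isomerise or epimerise, the C5 hydroxyl is free, and step 21 must first liberate the acid. The fallback sets out from 35 and comes back at 41 using a thioester that is lactonised directly. S-ethyl prop-2-enethioate F5 is made from acryloyl chloride and ethanethiol (Et3N, CH2Cl2, −78 °C). Cross-metathesis of 35 with it, using the catalyst of step 19, gives the aldehyde thioester F6. Nozaki–Hiyama–Kishi coupling with 12 gives the hydroxy thioester F7. AgOCOCF3 with Na2HPO4 in toluene at 60 °C under high dilution activates the thioester and closes the lactone to 41, with no acid-release step and no acyl-pyridinium intermediate.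

Further compounds
F1 | step 24 | 16,17-diol tert-butyl ester (38 without TBS) | O[C@@H](/C=C(\C)C/C=C\C[C@]1(C)O[C@@H](C(C)(C)C)OC1=O)[C@H](O)[C@@H](OC)C[C@@H](C)CCc1nc(co1)/C(C)=C/[C@H](O)[C@@H](C)/C=C/C(=O)OC(C)(C)C
F2 | step 24 | bromotetrahydrofuran hydroxy tert-butyl ester (C17-OH free) | CO[C@@H](C[C@@H](C)CCc1nc(co1)/C(C)=C/[C@H](O)[C@@H](C)/C=C/C(=O)OC(C)(C)C)[C@H]1O[C@](C)(C/C=C\C[C@]2(C)O[C@@H](C(C)(C)C)OC2=O)[C@@H](Br)[C@@H]1O
F3 | step 24 | bromotetrahydrofuran seco acid | CO[C@@H](C[C@@H](C)CCc1nc(co1)/C(C)=C/[C@H](O)[C@@H](C)/C=C/C(=O)O)[C@H]1O[C@](C)(C/C=C\C[C@]2(C)O[C@@H](C(C)(C)C)OC2=O)[C@@H](Br)[C@@H]1O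
F4 | step 16 | tertiary propargylic alcohol from 29 (both carbinol epimers) | CON(C)C(=O)[C@H](O[Si](C)(C)C(C)(C)C)[C@@H](OC)C[C@@H](C)CCc1nc(co1)C(C)(O)C#C
F5 | step 22 | S-ethyl prop-2-enethioate | C=CC(=O)SCC
F6 | step 22 | C1–C17 aldehyde S-ethyl (2E)-enethioate | O=C[C@H](O[Si](C)(C)C(C)(C)C)[C@@H](OC)C[C@@H](C)CCc1nc(co1)/C(C)=C/[C@H](O)[C@@H](C)/C=C/C(=O)SCC
F7 | step 22 | full-chain hydroxy S-ethyl thioester | O[C@@H](/C=C(\C)C/C=C\C[C@]1(C)O[C@@H](C(C)(C)C)OC1=O)[C@H](O[Si](C)(C)C(C)(C)C)[C@@H](OC)C[C@@H](C)CCc1nc(co1)/C(C)=C/[C@H](O)[C@@H](C)/C=C/C(=O)SCC
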